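Every bit of initiator that reacts becomes either a living end or spent initiator, and each monomer in chains has left the free monomer: these two balances carry the reckoning.

in all of them: free monomer 1.0 M; transfer agent 0.0300 M; capture agent 0.100 M; initiator 3 mol%; impurity 31 mM; time 5.0 h
- oak: temperature 50 °C
- alder: temperature 65 °C
- maple: temperature 35 °C

    living end + capture agent → trapped intermediate (k1 = 0.0198 L mol⁻¹ s⁻¹, Ea1 = 77.0 kJ mol⁻¹)
    initiator + impurity → spent initiator (k2 = 5.34 L mol⁻¹ s⁻¹, Ea2 = 53.0 kJ mol⁻¹)
    living end + transfer agent → dead chain (k3 = 0.0125 L mol⁻¹ s⁻¹, Ea3 = 61.0 kJ mol⁻¹)
    free monomer + initiator → living end + monomer in chains (k4 = 0.00580 L mol⁻¹ s⁻¹, Ea4 = 78.0 kJ mol⁻¹)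
    free monomer + living end → monomer in chains + living end, rate k5*[living end]*[free monomer] (k5 = 0.231 L mol⁻¹ s⁻¹, Ea5 = 45.0 kJ mol⁻¹)
    (constants at 50 °C)

- the constants hold at 50 °C; other temperatures follow from the activation energies

- which flask leads in amount of monomer in chains, in percent of the free monomer charged ("all alike" within 1.5 percentage points) (oak / alder / maple / all alike)
- how much monomer in chains is there at the end, in percent of the free monomer charged: oak
- how much monomer in chains is there at the end, in percent of the free monomer charged: alder
- how much monomer in chains is there at the end, in percent of the free monomer charged: maple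

You need two divisions of one rate by another, and time drops out of both.

First, initiator makes ends through its step with free monomer and is lost through its step with impurity. Dividing the two rates and summing gives E, the ends made: E = a ln(c(impurity charged)/c(impurity left)), where a is the initiation constant times c(free monomer) over the impurity constant. Once the initiator has reacted away, the balance says impurity left is 1.00 mM plus E. In oak, initiator lives at most 187 s, shorter than an end's 425 s, so you may put free monomer at its charge, which sets a slightly high.

Now bracket E. Put E at zero on the right: too little impurity left gives too many ends, a ceiling. That ceiling gives a floor, and the floor a better ceiling. The table shows the second round, where the floor is a floor up to that slight excess in a.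

Second, an end grows at the growth constant times c(free monomer), and dies by capture and transfer. The concentration of living ends cancels. So ln c(free monomer) falls, per unit of ends dying, by the reach, the growth constant over (capture constant × c(capture agent) + transfer constant × c(transfer agent)): in alder 60.1 L mol⁻¹. Reach times c(free monomer) is the kinetic chain length. Even in maple an end lasts 0.452 h, shorter than the run. Each end also took one monomer when it formed, so the part in chains is 1 − (1 − E/c(free monomer)) exp(−reach × E).

| Flask | Reach | a | Ends, ceiling | Ends, floor | Chains, floor | Chains, ceiling |
|---|---|---|---|---|---|---|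
| oak | 98.1 L mol⁻¹ | 1.09 mM | 2.52 mM | 2.36 mM | 20.9% | 22.1% |
| alder | 60.1 L mol⁻¹ | 1.64 mM | 3.57 mM | 3.14 mM | 17.5% | 19.6% |
| maple | 166 L mol⁻¹ | 0.691 mM | 1.73 mM | 1.68 mM | 24.5% | 25.1% |

In alder the ceiling of ends is less than the capture agent charged, so I reckon the reach on charged amounts. Maple's floor stands higher than oak's ceiling, and oak's floor higher than alder's ceiling, so my order is maple, oak, alder.

The forecast names maple, with 21.2% for oak, 18% for alder and 24.6% for maple, each inside its bracket, reasoning that “each end adds more monomer when cool”.

The flasks give 21.2% in oak, 18.1% in alder and 24.6% in maple, so maple leads. Maple's answer moves by 5 points at 2.8 mol% or 3.2 mol% of initiator. Now take alder with 0.40 M of capture agent. Its reach shrinks from 60.1 L mol⁻¹ to 16.6 L mol⁻¹. It ends with 0.00313 M of trapped intermediate and 1.14 × 10⁻⁴ M of dead chain, and these ends reckon to 5.54% in chains; that flask holds 5.56%.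

(The numbers come from no measurement; the flask was simulated.)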